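- The pitfall with green and grey is to read their gap as an effect of substrate concentration, when the two flasks also stop at different times.

| flask | substrate | first nucleophile | second nucleophile | remark | time |
|---|---|---|---|---|---|
| east | 0.24 M | 0.60 M | 1.2 M | run made earlier |  |
| north-east | 0.26 M | 0.60 M | 1.2 M | run made earlier |  |
| west | 0.35 M | 0.60 M | 1.2 M | run made earlier |  |
| green | 0.20 M | 0.600 M | 1.20 M |  | 0.80 h |
| grey | 0.40 M | 0.600 M | 1.20 M |  | 2.5 h |

| run | time / h | target / % |
|---|---|---|
| east | 0.200 | 43.8 |
| east | 0.500 | 44.0 |
| east | 1.00 | 41.2 |
| east | 2.50 | 33.0 |
| north-east | 0.200 | 45.0 |
| north-east | 0.500 | 46.1 |
| north-east | 1.00 | 42.6 |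
| north-east | 2.50 | 35.8 |
| west | 0.333 | 43.8 |
| west | 0.833 | 41.3 |
| west | 1.50 | 35.6 |
| west | 2.50 | 32.0 |

(readings scatter by 1 percentage point)

- the numbers in the tables scatter with a standard deviation of 1 percentage point

* which of the two ends with the higher amount of target, in percent of the substrate charged ("neither" if they lie within 2 percentage points) (green / grey / neither)
* target at the end, in percent of the substrate charged, green
* target at the end, in percent of the substrate charged, grey

- Take first just the main step, substrate to target. The east run stands at 43.8 % after 0.200 h and 44.0 % after 0.500 h, so we read the rise as over by then, and both asked times lie beyond that point.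
- Now add a slow loss of target. Each run falls after its second reading, and the mean first-order rate over the falling stretches gives a time of 7.09 h. We call this the apparent lifetime of target: the time in which target falls by a factor of e. It is a reading, and it is far longer than the rise.
- So we count lifetimes. Green runs 0.113 of them and keeps a factor 0.893, while grey runs 0.353 and keeps 0.703.
- Then comes the rest, the height before any loss. Dividing the survival out of a reading gives 47.2 % in the east run and 46.5 % in the west run, a step of 0.70 points for a scatter of 1 point. The lifetime count, on the same height, opens 9 points.
- Our own reckoning takes the east height for green and the west height for grey, which gives 42.1 % and 32.7 %.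
- The forecast says green, with 43 % and 32 %, on the ground “Green ends clearly higher, mainly because it is stopped earlier.” Its green lies a little above ours.
- The flask gives green as the higher, with 43.1 % for green and 32.7 % for grey, so forecast and count agree with it.

    second nucleophile + intermediate → other capture product (k = 0.820 /M/min)
    first nucleophile + intermediate → target (k = 2.80 /M/min)
    first nucleophile → decomposed reagent (k = 0.0450 /min)
    target ⇌ isomer of the product (K = 0.730, k = 0.00410 /min)
    substrate → intermediate (k = 0.170 /min)
    intermediate → solvolysis product (k = 0.170 /min)

- The substrate concentration is not the reason for the gap: green at grey's substrate concentration holds 41.1 %, whereas green taken to grey's time holds 34.2 %, so time is part of it. The main reason that green stands below full yield is the capture of intermediate by second nucleophile: without that step green holds 73.0 %. With the step to the isomer of the product struck out, grey holds 47.9 %, and the lifetime turns that into 33.7 % against the actual 32.7 %. In the neighbour flask with 0.48 M of second nucleophile, target plus isomer of the product come to 62.5 %, so the same lifetime gives 43.9 %, and that flask holds 42.6 %.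

The earlier runs and the new flask are calculated on assumed constants, and the scatter is random.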